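**Assumption:** brandisianin A has no stereocentres, so the route has no stereochemical issues. 2,5-Dimethoxyphenol and 2,4,6-trihydroxyacetophenone are taken as commercial.

**Retrosynthesis**
- Disconnect the C3–aryl bond (Suzuki–Miyaura) to 3-iodo-5,7-dihydroxychromone (12) and the aryl pinacol boronate (7).
- Chromone ring: 12 comes from phloroacetophenone (8) by enaminone formation and then I2-mediated cyclisation, so the pyranone ring is built before the coupling.
- B-ring: 7 comes from aryl bromide 5, made from 2,5-dimethoxyphenol (1) by para-bromination and O-prenylation.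
- The prenyl ether goes on early. A late prenylation could not distinguish the 4′-OH from the acidic 5/7-OH groups.

**Route**

Step 1
Reactants: 1 (2,5-dimethoxyphenol), 2 (N-bromosuccinimide)
Product: 3 (4-bromo-2,5-dimethoxyphenol)
Conditions: NBS (1.0 equiv), CH2Cl2, −78 °C to 0 °C
Reagents that add atoms: NBS, O=C1CCC(=O)N1Br (adds Br)
Why: Electrophilic aromatic bromination goes para to the strongly activating OH, at C4, which is also ortho to the 5-OMe; the other para positions relative to the OMe groups are blocked.

Step 2
Reactants: 3, 4 (prenyl bromide, 1-bromo-3-methylbut-2-ene)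
Product: 5 (1-bromo-2,5-dimethoxy-4-[(3-methylbut-2-en-1-yl)oxy]benzene)
Conditions: prenyl bromide (1.2 equiv), K2CO3, acetone, 50 °C
Reagents that add atoms: prenyl bromide, CC(C)=CCBr (adds the prenyl group)
Why: Williamson ether synthesis; the phenoxide is alkylated on oxygen in a polar aprotic solvent, and the SN2 reaction keeps the prenyl alkene unrearranged.

Step 3
Reactants: 5, 6 (2-isopropoxy-4,4,5,5-tetramethyl-1,3,2-dioxaborolane, iPrOBpin)
Product: 7 (2-[2,5-dimethoxy-4-(prenyloxy)phenyl]-4,4,5,5-tetramethyl-1,3,2-dioxaborolane)
Conditions: n-BuLi (1.05 equiv), THF, −78 °C, 30 min; then iPrOBpin (1.3 equiv), −78 °C to rt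
Reagents that add atoms: iPrOBpin, CC(C)OB1OC(C)(C)C(C)(C)O1 (adds Bpin)
Why: Br/Li exchange is much faster than any deprotonation or Wittig rearrangement of the prenyl ether at −78 °C. The aryllithium is then trapped as the boronate. Lithiation avoids Pd(0) in this step, which could ionise the allylic aryl ether.

Step 4
Reactants: 8 (2,4,6-trihydroxyacetophenone), 9 (N,N-dimethylformamide dimethyl acetal, DMF-DMA)
Product: 10 ((E)-3-(dimethylamino)-1-(2,4,6-trihydroxyphenyl)prop-2-en-1-one)
Conditions: DMF-DMA (2.5 equiv), toluene, 80 °C, 3 h
Reagents that add atoms: DMF-DMA, CN(C)C(OC)OC (adds the =CH–NMe2 unit)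
Why: The acetyl CH3 condenses with DMF-DMA (enaminone formation, loss of MeOH). The hydrogen-bonded 2,6-OH groups stay intact.

Step 5
Reactants: 10, 11 (iodine)
Product: 12 (5,7-dihydroxy-3-iodo-4H-chromen-4-one)
Conditions: I2 (1.2 equiv), THF, rt, 2 h; aq Na2S2O3 work-up
Reagents that add atoms: I2, II (adds I)
Why: Electrophilic iodination of the nucleophilic enaminone α-carbon, then attack of the 2′-OH on the iminium and loss of HNMe2, closes the pyranone ring (iodocyclisation) and gives the 3-iodochromone.

Step 6
Reactants: 7, 12
Product: 13 (brandisianin A, 5,7-dihydroxy-3-[2,5-dimethoxy-4-(prenyloxy)phenyl]chromen-4-one)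
Conditions: Pd(PPh3)4 (5 mol%), Na2CO3 (4 equiv), dioxane/H2O 4:1, 80 °C, 4 h; then quench with aq citric acid to pH ~5
Reagents that add atoms: none
Why: Suzuki–Miyaura cross-coupling at the reactive vinyl C–I bond. Extra base covers the acidic phenols, which stay free, and the weakly acidic quench protonates the 7-phenoxide without cleaving the prenyl ether.

**Checks**
- B-ring mapping: in 5 and 7 the C–Br/C–B carbon has an ortho OMe, and the other OMe sits ortho to the O-prenyl. In the target, C1′ is attached, 2′-OMe is ortho, 5′-OMe is ortho to the 4′-O-prenyl, and 3′ and 6′ are H. This matches the target SMILES.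
- Atom count: C22H22O7 (C9 chromone core + C13 B-ring/prenyl unit).
- Protecting groups: none are used. The prenyl ether survives NBS at low temperature, K2CO3, the −78 °C lithiation, and the mild Pd/base conditions. No strong acid is used.
- Stereocentres: none in the target, and the prenyl alkene geometry is irrelevant because it is trisubstituted with two identical methyl ends.

**Compound list**
1 | 2,5-dimethoxyphenol | Oc1cc(OC)ccc1OC | starting material
2 | N-bromosuccinimide | O=C1CCC(=O)N1Br | starting material (reagent)
3 | 4-bromo-2,5-dimethoxyphenol | Oc1cc(OC)c(Br)cc1OC | intermediate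
4 | prenyl bromide | CC(C)=CCBr | starting material (reagent)
5 | 1-bromo-2,5-dimethoxy-4-(prenyloxy)benzene | CC(C)=CCOc1cc(OC)c(Br)cc1OC | intermediate
6 | 2-isopropoxy-4,4,5,5-tetramethyl-1,3,2-dioxaborolane | CC(C)OB1OC(C)(C)C(C)(C)O1 | starting material (reagent)
7 | 2,5-dimethoxy-4-(prenyloxy)phenyl-Bpin | CC(C)=CCOc1cc(OC)c(B2OC(C)(C)C(C)(C)O2)cc1OC | intermediate
8 | 2,4,6-trihydroxyacetophenone | CC(=O)c1c(O)cc(O)cc1O | starting material
9 | DMF-DMA | CN(C)C(OC)OC | starting material (reagent)
10 | (E)-3-(dimethylamino)-1-(2,4,6-trihydroxyphenyl)prop-2-en-1-one | CN(C)/C=C/C(=O)c1c(O)cc(O)cc1O | intermediate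
11 | iodine | II | starting material (reagent)
12 | 5,7-dihydroxy-3-iodochromone | O=c1c(I)coc2cc(O)cc(O)c12 | intermediate
13 | brandisianin A | COc1cc(-c2coc3cc(O)cc(O)c3c2=O)c(OC)cc1OCC=C(C)C | target

**Totals:** 6 steps in total; longest linear sequence 4 steps (1→3→5→7→13, or equally 8→10→12→13).

**Three steps most likely to fail**
1. **Step 6 (Suzuki on the free polyphenol, with Pd(0) and an allylic aryl ether).** Pd(0) could cleave the prenyl ether, or the phenoxide could poison the catalyst.
   - Fallback: change the approach to a Pd-free isoflavone synthesis. Friedel–Crafts acylation of phloroglucinol with 2,5-dimethoxy-4-(prenyloxy)phenylacetic acid (homologated from 5) gives a deoxybenzoin, which is closed with MsCl/BF3·Et2O/DMF.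
2. **Step 5 (I2 cyclisation on the electron-rich phloroglucinol ring).** Competing iodination of the A-ring could occur.
   - Fallback: use the 4,6-bis-MOM-protected 2-hydroxyacetophenone, so the ring is blocked and deactivated. Run enaminone formation, iodocyclisation and Suzuki coupling, then remove the MOM groups with mild Lewis acid (MgBr2·OEt2/EtSH) that spares the prenyl ether.
3. **Step 4 (DMF-DMA with acidic phenols).** O-Methylation of the 4-OH, or incomplete enaminone formation, could occur.
   - Fallback: drop DMF-DMA and build 5,7-dihydroxychromone from 8 by Claisen formylation (HCO2Et/NaH) and acid cyclisation. Then install C3 by a different route, such as Vilsmeier-type 3-formylchromone chemistry on the bis-MOM compound.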